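**Retrosynthetic overview**
1. Target 19 ⇐ diol 17 + 3,4-dimethoxybenzoyl chloride 18 (acylation of the secondary OH only); 17 ⇐ ene-dione 15 (hydroxyl-directed reduction) ⇐ enone 14 (γ-C–H oxidation).
2. 14 ⇐ cross-conjugated dienone 12 by the proposed new alkoxide-directed conjugate methylation, which creates the quaternary C8a and the trans ring fusion.
3. 12 ⇐ methoxycycloheptatriene carbinol 10 (enol ether hydrolysis) ⇐ azulenone 9 + i-PrMgCl (tertiary carbinol C3).
4. 9 ⇐ diazoketone 7 by an enantioselective intramolecular Buchner reaction: the five-membered ring closes first (norcaradiene 8), then the arene opens to the seven-membered ring in the same step.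
5. 7 ⇐ 3-methoxy-4-methylbenzaldehyde 1 + malonic acid 2, then diazomethane.

Assumption: the bis(oxazoline) antipode that gives (8aR)-9 is used (written as (S,S)-t-Bu-BOX, to be fixed by a test run); positions in the Why lines follow the azulene numbering of the target (C3 carbinol, C3a ring-fusion CH, C4 ester carbon, C7 ketone, C8a quaternary carbon).

**Route**

Step 1
Reactants: 1 3-methoxy-4-methylbenzaldehyde; 2 malonic acid
Product: 4 (E)-3-(3-methoxy-4-methylphenyl)prop-2-enoic acid, via arylidenemalonic acid 3 (not isolated)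
Conditions: pyridine, piperidine (cat.), 100 °C; then aq. HCl
Reagents that add atoms: malonic acid 2 OC(=O)CC(=O)O
Why: Knoevenagel–Doebner condensation; the arylidenemalonic acid 3 decarboxylates in hot pyridine to the (E)-cinnamic acid, and no stereocentre is formed.

Step 2
Reactants: 4 (E)-3-(3-methoxy-4-methylphenyl)prop-2-enoic acid
Product: 5 3-(3-methoxy-4-methylphenyl)propanoic acid
Conditions: H2 (1 atm), 10% Pd/C, EtOAc, rt
Reagents that add atoms: none
Why: Heterogeneous catalytic hydrogenation reduces only the conjugated C=C; the anisole ring and the acid are inert at 1 atm H2.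

Step 3
Reactants: 5 3-(3-methoxy-4-methylphenyl)propanoic acid
Product: 7 1-diazo-4-(3-methoxy-4-methylphenyl)butan-2-one, via acid chloride 6 (not isolated)
Conditions: (COCl)2, DMF (cat.), CH2Cl2, 0 °C to rt; then CH2N2 (3 equiv), Et2O, 0 °C
Reagents that add atoms: oxalyl chloride ClC(=O)C(=O)Cl (chlorine of 6); diazomethane C=[N+]=[N-]
Why: Acyl chloride formation followed by acylation of diazomethane (first stage of the Arndt–Eistert sequence) gives the α-diazoketone; a second equivalent of diazomethane scavenges HCl so no chloromethyl ketone forms.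

Step 4
Reactants: 7 1-diazo-4-(3-methoxy-4-methylphenyl)butan-2-one
Product: 9 (8aR)-5-methoxy-6-methyl-3,8a-dihydroazulen-1(2H)-one, via norcaradiene tautomer 8 (not isolated)
Conditions: [Cu(MeCN)4]PF6 (5 mol %), (S,S)-t-Bu-BOX (6 mol %), NaBArF4 (6 mol %), CH2Cl2, 40 °C, slow addition of 7; filtered through neutral alumina, used at once
Reagents that add atoms: none
Why: Enantioselective intramolecular Buchner reaction; the copper–bis(oxazoline) carbenoid cyclopropanates the arene bond between the ipso carbon and the ortho carbon para to OMe, norcaradiene 8 opens by 6π-electrocyclisation, and the chiral catalyst sets the ring-fusion CH (C3a of the target).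

Step 5
Reactants: 9 (8aR)-5-methoxy-6-methyl-3,8a-dihydroazulen-1(2H)-one
Product: 10 (1R,8aR)-5-methoxy-6-methyl-1-(propan-2-yl)-1,2,3,8a-tetrahydroazulen-1-ol
Conditions: i-PrMgCl (1.5 equiv), LaCl3·2LiCl (0.3 equiv), THF, −20 °C; aq. NH4Cl
Reagents that add atoms: isopropylmagnesium chloride CC(C)[Mg]Cl
Why: Lanthanide-promoted Grignard 1,2-addition (enolisation suppressed); isopropyl enters the cyclopentanone face that carries the ring-fusion hydrogen, anti to the seven-membered ring, so the new carbinol C3 has OH cis to the ring carbon C4 and isopropyl cis to H-3a, as in the target.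

Step 6
Reactants: 10 (1R,8aR)-5-methoxy-6-methyl-1-(propan-2-yl)-1,2,3,8a-tetrahydroazulen-1-ol
Product: 12 (3R,3aR)-3-hydroxy-6-methyl-3-(propan-2-yl)-2,3,3a,4-tetrahydroazulen-7(1H)-one, via skipped dienone 11 (not isolated)
Conditions: 0.5 M HCl, THF, 0 °C to rt
Reagents that add atoms: water O
Why: Acid hydrolysis of the methyl dienol ether gives the β,γ-unsaturated ketone 11, which isomerises under the same acid into the cross-conjugated dienone (enol ether hydrolysis then conjugation); C3 is untouched, and C3a, should it equilibrate through the dienol, prefers this epimer with C4 trans to isopropyl.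

Step 7
Reactants: 12 (3R,3aR)-3-hydroxy-6-methyl-3-(propan-2-yl)-2,3,3a,4-tetrahydroazulen-7(1H)-one
Product: 14 (3R,3aR,8aR)-3-hydroxy-6,8a-dimethyl-3-(propan-2-yl)-1,2,3,3a,4,8a-hexahydroazulen-7(8H)-one, via dimethylaluminium alkoxide 13 (not isolated)
Conditions: AlMe3 (3 equiv), CH2Cl2, −78 to 0 °C; aq. Rochelle salt
Reagents that add atoms: trimethylaluminium C[Al](C)C
Why: Proposed new method: AlMe3 first forms the dimethylaluminium alkoxide 13 at the C3 hydroxyl, a second AlMe3 activates the C7 carbonyl, and the oxygen-bound Al–CH3 is passed through a six-membered transition state (O–Al–CH3···C8a–C3a–C3) to the β-carbon C8a on the face of the oxygen, giving the C8a methyl cis to the C3 hydroxyl and trans to H-3a (trans ring fusion) and steering attack to the hindered β,β-disubstituted terminus instead of the open C5; the closest known reaction type is the hydroxyl-directed conjugate addition of trimethylaluminium to 4-hydroxycyclohexa-2,5-dienones (and the chelation-controlled conjugate addition of alkylmagnesium alkoxides to γ-hydroxy alkenenitriles), here extended to a δ-alkoxide, a cross-conjugated dienone and a quaternary centre.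

Step 8
Reactants: 14 (3R,3aR,8aR)-3-hydroxy-6,8a-dimethyl-3-(propan-2-yl)-1,2,3,3a,4,8a-hexahydroazulen-7(8H)-one
Product: 15 (3R,3aR,8aR)-3-hydroxy-6,8a-dimethyl-3-(propan-2-yl)-1,2,3,3a,8,8a-hexahydroazulene-4,7-dione
Conditions: Rh2(cap)4 (1 mol %), t-BuOOH (70% aq., 5 equiv), 1,2-dichloroethane, 40 °C
Reagents that add atoms: tert-butyl hydroperoxide CC(C)(C)OO
Why: Dirhodium caprolactamate/TBHP allylic oxidation; the tert-butylperoxyl radical abstracts the enone-activated γ-hydrogen at C4 and the mixed peroxide collapses to the ketone, giving the ene-1,4-dione, with C3a expected to remain trans-fused because this keeps C4 cis to the hydrogen-bonding hydroxyl and trans to isopropyl.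

Step 9
Reactants: 15 (3R,3aR,8aR)-3-hydroxy-6,8a-dimethyl-3-(propan-2-yl)-1,2,3,3a,8,8a-hexahydroazulene-4,7-dione
Product: 17 (3R,3aS,4S,8aR)-3,4-dihydroxy-6,8a-dimethyl-3-(propan-2-yl)-1,2,3,3a,4,8a-hexahydroazulen-7(8H)-one, via alkoxyborohydride 16 (not isolated)
Conditions: Me4NBH(OAc)3 (5 equiv), MeCN/AcOH 1:1, −30 °C; aq. Rochelle salt
Reagents that add atoms: tetramethylammonium triacetoxyborohydride C[N+](C)(C)C.CC(=O)O[BH-](OC(C)=O)OC(C)=O (boron, acetate and counter-ion of 16; 17 gains only hydrogen)
Why: Evans–Saksena hydroxyl-directed reduction; the C3 hydroxyl exchanges onto boron (16) and delivers hydride intramolecularly to the C4 ketone from its own face, giving the anti-1,3-diol (4S), while the unassisted C7 enone carbonyl is not reduced.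

Step 10
Reactants: 17 (3R,3aS,4S,8aR)-3,4-dihydroxy-6,8a-dimethyl-3-(propan-2-yl)-1,2,3,3a,4,8a-hexahydroazulen-7(8H)-one; 18 3,4-dimethoxybenzoyl chloride
Product: 19 (3R,3aS,4S,8aR)-3-hydroxy-6,8a-dimethyl-7-oxo-3-(propan-2-yl)-1,2,3,3a,4,7,8,8a-octahydroazulen-4-yl 3,4-dimethoxybenzoate
Conditions: DMAP (0.2 equiv), Et3N (2 equiv), CH2Cl2, 0 °C to rt
Reagents that add atoms: 3,4-dimethoxybenzoyl chloride 18 COc1ccc(C(=O)Cl)cc1OC
Why: DMAP-catalysed acylation (nucleophilic-catalysis esterification) takes the secondary allylic C4 hydroxyl only; the tertiary C3 hydroxyl is too hindered to react.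

**Compound list**
1 | 3-methoxy-4-methylbenzaldehyde | COc1cc(C=O)ccc1C | starting material
2 | malonic acid (propanedioic acid) | OC(=O)CC(=O)O | starting material
3 | 2-[(3-methoxy-4-methylphenyl)methylidene]propanedioic acid | COc1cc(C=C(C(=O)O)C(=O)O)ccc1C | intermediate
4 | (E)-3-(3-methoxy-4-methylphenyl)prop-2-enoic acid | COc1cc(/C=C/C(=O)O)ccc1C | intermediate
5 | 3-(3-methoxy-4-methylphenyl)propanoic acid | COc1cc(CCC(=O)O)ccc1C | intermediate
6 | 3-(3-methoxy-4-methylphenyl)propanoyl chloride | COc1cc(CCC(=O)Cl)ccc1C | intermediate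
7 | 1-diazo-4-(3-methoxy-4-methylphenyl)butan-2-one | COc1cc(CCC(=O)C=[N+]=[N-])ccc1C | intermediate
8 | norcaradiene valence tautomer of 9: 9-methoxy-8-methyltricyclo[4.4.0.0(1,5)]deca-7,9-dien-4-one, cyclopropane cis-fused to both rings, apex CH configured as C8a of 9 | O=C1CC[C@@]23C=C(OC)C(C)=C[C@@H]2[C@@H]13 | intermediate
9 | (8aR)-5-methoxy-6-methyl-3,8a-dihydroazulen-1(2H)-one | C1=CC(C)=C(OC)C=C2CCC(=O)[C@H]12 | intermediate
10 | (1R,8aR)-5-methoxy-6-methyl-1-(propan-2-yl)-1,2,3,8a-tetrahydroazulen-1-ol | C1=CC(C)=C(OC)C=C2CC[C@@](O)(C(C)C)[C@H]12 | intermediate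
11 | (3R,3aR)-3-hydroxy-6-methyl-3-(propan-2-yl)-2,3,3a,6-tetrahydroazulen-7(1H)-one (C6 epimer mixture) | C1=CC(C)C(=O)C=C2CC[C@@](O)(C(C)C)[C@H]12 | intermediate
12 | (3R,3aR)-3-hydroxy-6-methyl-3-(propan-2-yl)-2,3,3a,4-tetrahydroazulen-7(1H)-one | C1C=C(C)C(=O)C=C2CC[C@@](O)(C(C)C)[C@H]12 | intermediate
13 | dimethylaluminium alkoxide of 12 (Al on the C3 oxygen) | C1C=C(C)C(=O)C=C2CC[C@@](O[Al](C)C)(C(C)C)[C@H]12 | intermediate
14 | (3R,3aR,8aR)-3-hydroxy-6,8a-dimethyl-3-(propan-2-yl)-1,2,3,3a,4,8a-hexahydroazulen-7(8H)-one | C1C=C(C)C(=O)C[C@@]2(C)CC[C@@](O)(C(C)C)[C@H]12 | intermediate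
15 | (3R,3aR,8aR)-3-hydroxy-6,8a-dimethyl-3-(propan-2-yl)-1,2,3,3a,8,8a-hexahydroazulene-4,7-dione | O=C1C=C(C)C(=O)C[C@@]2(C)CC[C@@](O)(C(C)C)[C@H]12 | intermediate
16 | tetramethylammonium diacetoxy(hydrido)borate ester on the C3 oxygen of 15 | O=C1C=C(C)C(=O)C[C@@]2(C)CC[C@@](O[BH-](OC(C)=O)OC(C)=O)(C(C)C)[C@H]12.C[N+](C)(C)C | intermediate
17 | (3R,3aS,4S,8aR)-3,4-dihydroxy-6,8a-dimethyl-3-(propan-2-yl)-1,2,3,3a,4,8a-hexahydroazulen-7(8H)-one | O[C@H]1C=C(C)C(=O)C[C@@]2(C)CC[C@@](O)(C(C)C)[C@H]12 | intermediate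
18 | 3,4-dimethoxybenzoyl chloride | COc1ccc(C(=O)Cl)cc1OC | starting material
19 | (3R,3aS,4S,8aR)-3-hydroxy-6,8a-dimethyl-7-oxo-3-(propan-2-yl)-1,2,3,3a,4,7,8,8a-octahydroazulen-4-yl 3,4-dimethoxybenzoate | COc1ccc(C(=O)O[C@H]2C=C(C)C(=O)C[C@@]3(C)CC[C@@](O)(C(C)C)[C@H]23)cc1OC | target

**Totals**
Total step count: 10. Longest linear sequence: 10 steps (1 → 19; 2 and 18 are bought).

**Steps most likely to fail, with fallbacks**

Step 7 (the proposed new directed methylation). The risks are 1,2-addition at C7, no methyl transfer, or fragmentation of the aluminium alkoxide. The fallback uses known silicon-tethered radical chemistry and delivers the same carbon from the same oxygen. It sets out from 12: the tertiary hydroxyl is silylated with (bromomethyl)chlorodimethylsilane (Et3N, DMAP, CH2Cl2) to give the (bromomethyl)dimethylsilyl ether of 12 F5. Bu3SnH/AIBN (benzene, 80 °C, slow addition) generates the α-silyl radical, which closes 6-exo onto the dienone β-carbon C8a, necessarily cis to the oxygen, to give the bridged siloxane F6. Protodesilylation with TBAF in DMF at 70 °C cleaves Si–C and Si–O and leaves the methyl group, so the fallback comes back to the route at 14.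

Step 4 (asymmetric Buchner reaction). The electron-rich methoxyarene may give the 2-tetralone by aromatic substitution, the enol-ether azulenone is acid-labile, and the ee on this substrate is untested. The fallback replaces arene cyclopropanation by alkene cyclopropanation. It sets out from 5: Birch reduction (Li, NH3, t-BuOH, THF, −78 °C) gives 3-(5-methoxy-4-methylcyclohexa-1,4-dien-1-yl)propanoic acid F1. This is activated with isobutyl chloroformate/N-methylmorpholine as the mixed isobutyl carbonic anhydride F2 and treated with diazomethane to give 1-diazo-4-(5-methoxy-4-methylcyclohexa-1,4-dien-1-yl)butan-2-one F3. Copper(I)/bis(oxazoline)-catalysed intramolecular cyclopropanation of the trisubstituted ring alkene gives the tricyclic cyclopropyl ketone 9-methoxy-8-methyltricyclo[4.4.0.0(1,5)]dec-8-en-4-one F4. DDQ dehydrogenation then gives norcaradiene 8, which opens spontaneously, so the fallback comes back to the route at 9.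

Step 8 (γ-C–H oxidation). The risks are competing oxidation of the C6 methyl group, low conversion at the hindered C4 methylene, or base-free retro-aldol of the product. The fallback goes through the dienol ether. It sets out from 14: TMSOTf/Et3N (CH2Cl2, 0 °C) gives the linear bis(trimethylsilyl) dienol ether F7 (the tertiary hydroxyl is silylated as well). Vinylogous Rubottom oxidation (mCPBA, NaHCO3, CH2Cl2, −20 °C; citric acid work-up) gives the 4-hydroxy enone F8 as a mixture of C4 epimers. MnO2 oxidises the allylic alcohol, so the fallback comes back to the route at 15; the C4 configuration of F8 does not matter because step 9 sets it.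

Further compounds
F1 | step 4 | 3-(5-methoxy-4-methylcyclohexa-1,4-dien-1-yl)propanoic acid | COC1=C(C)CC=C(CCC(=O)O)C1
F2 | step 4 | mixed isobutyl carbonic anhydride of F1 | COC1=C(C)CC=C(CCC(=O)OC(=O)OCC(C)C)C1
F3 | step 4 | 1-diazo-4-(5-methoxy-4-methylcyclohexa-1,4-dien-1-yl)butan-2-one | COC1=C(C)CC=C(CCC(=O)C=[N+]=[N-])C1
F4 | step 4 | 9-methoxy-8-methyltricyclo[4.4.0.0(1,5)]dec-8-en-4-one, cyclopropane configured as in 8 | O=C1CC[C@@]23CC(OC)=C(C)C[C@@H]2[C@@H]13
F5 | step 7 | (bromomethyl)dimethylsilyl ether of 12 (on the C3 oxygen) | C1C=C(C)C(=O)C=C2CC[C@@](O[Si](C)(C)CBr)(C(C)C)[C@H]12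
F6 | step 7 | bridged siloxane: C8a–CH2–SiMe2–O–C3 tether on the skeleton of 14 | C1C=C(C)C(=O)C[C@@]2(C[Si](C)(C)O3)CC[C@@]3(C(C)C)[C@H]12
F7 | step 8 | bis(trimethylsilyl) derivative of 14: C7 dienol ether (C4=C5, C6=C7) and C3 silyl ether | C1=CC(C)=C(O[Si](C)(C)C)C[C@@]2(C)CC[C@@](O[Si](C)(C)C)(C(C)C)[C@H]12
F8 | step 8 | (3R,3aS,8aR)-3,4-dihydroxy-6,8a-dimethyl-3-(propan-2-yl)-1,2,3,3a,4,8a-hexahydroazulen-7(8H)-one, C4 epimer mixture | OC1C=C(C)C(=O)C[C@@]2(C)CC[C@@](O)(C(C)C)[C@H]12
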